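**Assumption:** the target has no stereocentre (it is achiral), so there is no enantiomer to control; the route only has to deliver the constitution.

## Retrosynthetic overview

1. Target 11 ⇐ thiophenophane diyne lactone 9, by Raney-nickel hydrogenation and reductive desulfurization. The thiophene is destroyed and C≡C–thienylene–C≡C becomes (CH2)8.
2. Macrocycle 9 ⇐ 2,5-diiodothiophene 3 + acyclic diyne ester 6, by a one-pot double Sonogashira coupling. The ring is closed by C–C bond formation, not by lactonization.
3. Ester 6 ⇐ undec-10-ynoic acid 4 + undec-10-yn-1-ol 5; diiodide 3 ⇐ thiophene 1. Carbon count: 11 + 4 + 11 = 26.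
4. Ring order: the thiophene is present from the start, the macrocycle is the only ring formed (step 3), and the thiophene ring is excised in step 4.

## Route

Step 1
Reactants: 1 thiophene
Product: 3 2,5-diiodothiophene, via 2-iodothiophene 2 (not isolated)
Conditions: NIS (2.2 equiv), TsOH·H2O (10 mol%), EtOH, rt
Reagents that add atoms: N-iodosuccinimide (NIS), O=C1CCC(=O)N1I
Why: Electrophilic aromatic iodination (SEAr) by acid-activated NIS goes cleanly at both α-positions of thiophene, since the first iodine (2) does not shut down the remaining α-position.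

Step 2
Reactants: 4 undec-10-ynoic acid; 5 undec-10-yn-1-ol
Product: 6 undec-10-yn-1-yl undec-10-ynoate
Conditions: DCC (1.1 equiv), DMAP (10 mol%), CH2Cl2, 0 °C → rt
Reagents that add atoms: none
Why: Steglich esterification of an unhindered primary alcohol with an unhindered acid; the terminal alkynes are inert to carbodiimide/DMAP.

Step 3
Reactants: 3 2,5-diiodothiophene; 6 undec-10-yn-1-yl undec-10-ynoate
Product: 9 [23](2,5)thiophenophane diyne lactone (cyclic ester of 11-[5-(11-hydroxyundec-1-yn-1-yl)thiophen-2-yl]undec-10-ynoic acid), via alcohol-side mono-coupled iodide 7 (not isolated), via acid-side mono-coupled iodide 8 (not isolated)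
Conditions: Pd(PPh3)4 (10 mol%), CuI (20 mol%), Et3N/THF (1:5), rigorously degassed, 45 °C; 3 + 6 (1:1 in THF) added by syringe pump over 24 h, final 2 mM
Reagents that add atoms: none
Why: Sonogashira coupling run twice in one pot: the intermolecular coupling gives 7 or 8 (either alkyne may react first, both converge), and the remaining C–I bond, activated by the new alkynyl group, then closes the strain-free ring intramolecularly under pseudo-high dilution; no stereocentre is formed.

Step 4
Reactants: 9 [23](2,5)thiophenophane diyne lactone
Product: 11 26-hexacosanolide (oxacycloheptacosan-2-one), via saturated thiophenophane lactone 10 (not isolated)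
Conditions: Raney Ni (W-2, washed neutral, large excess), H2 (1 atm), THF, rt 2 h then 65 °C
Reagents that add atoms: none
Why: Raney-nickel hydrogenation and reductive desulfurization (Gol'dfarb-type thiophene excision): the two alkynes are saturated at rt to give 10, then C–S hydrogenolysis and saturation of the freed diene turn the thiophene into four CH2 groups, while the lactone is inert to neutral Raney Ni in an aprotic solvent; no stereocentre is formed.

## Compound list

1 | thiophene | c1ccsc1 | starting material
2 | 2-iodothiophene | Ic1cccs1 | intermediate (not isolated)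
3 | 2,5-diiodothiophene | Ic1ccc(I)s1 | intermediate
4 | undec-10-ynoic acid | C#CCCCCCCCCC(=O)O | starting material
5 | undec-10-yn-1-ol | C#CCCCCCCCCCO | starting material
6 | undec-10-yn-1-yl undec-10-ynoate | C#CCCCCCCCCC(=O)OCCCCCCCCCC#C | intermediate
7 | 11-(5-iodothiophen-2-yl)undec-10-yn-1-yl undec-10-ynoate | C#CCCCCCCCCC(=O)OCCCCCCCCCC#Cc1ccc(I)s1 | intermediate (not isolated)
8 | undec-10-yn-1-yl 11-(5-iodothiophen-2-yl)undec-10-ynoate | Ic1ccc(s1)C#CCCCCCCCCC(=O)OCCCCCCCCCC#C | intermediate (not isolated)
9 | [23](2,5)thiophenophane diyne lactone: cyclic ester of 11-[5-(11-hydroxyundec-1-yn-1-yl)thiophen-2-yl]undec-10-ynoic acid | O=C1CCCCCCCCC#Cc2ccc(s2)C#CCCCCCCCCCO1 | intermediate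
10 | saturated thiophenophane lactone: cyclic ester of 11-[5-(11-hydroxyundecyl)thiophen-2-yl]undecanoic acid | O=C1CCCCCCCCCCc2ccc(s2)CCCCCCCCCCCO1 | intermediate (not isolated)
11 | 26-hexacosanolide (oxacycloheptacosan-2-one) | O=C1CCCCCCCCCCCCCCCCCCCCCCCCCO1 | target

## Step count and risk

Total step count: 4. Longest linear sequence: 3 steps (1 → 3 → 9 → 11, or 4 + 5 → 6 → 9 → 11).

The three steps most likely to fail, in order of risk:

**Step 3 (double Sonogashira macrocyclization; oligomers or Glaser products may dominate).** The fallback sets out from 3 (with 5 and 4) and closes the ring at the ester bond instead. Sonogashira coupling of 5 with an excess of 3 (3 equiv; Pd(PPh3)2Cl2, CuI, Et3N, THF, rt) gives 11-(5-iodothiophen-2-yl)undec-10-yn-1-ol F1. A second Sonogashira coupling of F1 with 4 under the same conditions gives the seco acid 11-[5-(11-hydroxyundec-1-yn-1-yl)thiophen-2-yl]undec-10-ynoic acid F2. Yamaguchi activation (2,4,6-trichlorobenzoyl chloride, Et3N, THF) gives the mixed 2,4,6-trichlorobenzoic anhydride of the seco acid F3, which is added slowly to DMAP in toluene at 80 °C and lactonizes. The fallback comes back to the route at 9.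

**Step 4 (one-pot hydrogenation and desulfurization inside the macrocycle; risk of incomplete sulfur removal or lactone cleavage on basic nickel).** The fallback sets out from 9 and moves the reduction to the open chain in alkali. Hot NaOH in aqueous EtOH opens the lactone to sodium 11-[5-(11-hydroxyundec-1-yn-1-yl)thiophen-2-yl]undec-10-ynoate F4. Ni–Al alloy added in portions to the same solution at 90 °C saturates the alkynes and removes the sulfur to give sodium 26-hydroxyhexacosanoate F5. Acidification with HCl gives 26-hydroxyhexacosanoic acid F6. Yamaguchi macrolactonization through the mixed 2,4,6-trichlorobenzoic anhydride of 26-hydroxyhexacosanoic acid F7 (Et3N, THF; then slow addition to DMAP, toluene, reflux, high dilution) closes the ring. The fallback comes back to the route at 11.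

**Step 1 (mixtures of mono-, di- and over-iodinated thiophene; thiophene is volatile).** The fallback sets out from 1 and replaces electrophilic substitution by double deprotonation. n-BuLi (2.5 equiv) with TMEDA in hexane at reflux gives 2,5-dilithiothiophene F8, which is quenched with I2 in THF at −78 °C. The fallback comes back to the route at 3.

## Further compounds

F1 | step 3 | 11-(5-iodothiophen-2-yl)undec-10-yn-1-ol | OCCCCCCCCCC#Cc1ccc(I)s1
F2 | step 3 | 11-[5-(11-hydroxyundec-1-yn-1-yl)thiophen-2-yl]undec-10-ynoic acid | OC(=O)CCCCCCCCC#Cc1ccc(s1)C#CCCCCCCCCCO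
F3 | step 3 | mixed 2,4,6-trichlorobenzoic anhydride of the seco acid | OCCCCCCCCCC#Cc1ccc(s1)C#CCCCCCCCCC(=O)OC(=O)c1c(Cl)cc(Cl)cc1Cl
F4 | step 4 | sodium 11-[5-(11-hydroxyundec-1-yn-1-yl)thiophen-2-yl]undec-10-ynoate | [Na+].[O-]C(=O)CCCCCCCCC#Cc1ccc(s1)C#CCCCCCCCCCO
F5 | step 4 | sodium 26-hydroxyhexacosanoate | [Na+].[O-]C(=O)CCCCCCCCCCCCCCCCCCCCCCCCCO
F6 | step 4 | 26-hydroxyhexacosanoic acid | OC(=O)CCCCCCCCCCCCCCCCCCCCCCCCCO
F7 | step 4 | mixed 2,4,6-trichlorobenzoic anhydride of 26-hydroxyhexacosanoic acid | OCCCCCCCCCCCCCCCCCCCCCCCCCC(=O)OC(=O)c1c(Cl)cc(Cl)cc1Cl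
F8 | step 1 | 2,5-dilithiothiophene | [Li]c1ccc([Li])s1
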